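**Plan**
- Retrosynthesis: the C2-symmetric C40 polyene is cut at C11=C12 and C11′=C12′ (twofold Wittig: two identical C15 phosphonium salts plus the C10 dialdehyde). Each C15 unit is cut at C8–C9 (Negishi coupling with a C4 iodoenoate), and each ring at C1–C2 and C5–C6 (Diels–Alder).
- Enabling feature: in each ε-ring the array C1(CH3)2–C6H–C7(–C8) is the skeleton of mesityl oxide, and C2–C3(O)–C4–C5–C18 is a 2-silyloxypenta-1,3-diene. One [4+2] event therefore delivers every ring atom with its substituent, with the quaternary C1 next to the stereocentre C6.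
- Forward order: ring (steps 1–2), acetyl to ethynyl (3), C7–C11 dienoate by hydrozirconation and Negishi coupling (4), enol ether to C4=C5 enone (5), C3 carbinol (6), C15 phosphonium salt (7–9), twofold chain joining and deprotection (10–11).
- Stereochemistry: C6 from the chiral oxazaborolidinium catalyst in the cycloaddition; C3 from a CBS reduction (trans to the C6 chain); 7E from syn-hydrozirconation, 9E from the iodoenoate, 11E/11′E from Wittig olefination plus thermal equilibration, the central triene from the dialdehyde.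

Key step: step 2

Assumption: the oxazaborolidinium ion from (S)-α,α-diphenylprolinol is taken to shield the Re face of the α-carbon of mesityl oxide. This sense is inferred by analogy and is not secured for an s-cis β,β-disubstituted enone; if correlation of the cycloadduct shows the opposite sense, the (R)-prolinol catalyst is used with no other change.

**Step 1**
Reactants: 1 (3E)-pent-3-en-2-one
Product: 2 tert-butyldimethyl{[(3E)-penta-1,3-dien-2-yl]oxy}silane (TBS = tert-butyldimethylsilyl)
Conditions: TBSOTf (1.1 equiv), Et3N (1.5 equiv), Et2O, 0 °C → rt; distillation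
Reagents that add atoms: tert-butyldimethylsilyl trifluoromethanesulfonate, CC(C)(C)[Si](C)(C)OS(=O)(=O)C(F)(F)F
Why: Soft enolisation (O-silylation of the enone, then deprotonation of the acetyl methyl by Et3N) should give the cross-conjugated 2-silyloxydiene with the (E)-propenyl unit unchanged (silyl enol ether formation).

**Step 2**
Reactants: 2 tert-butyldimethyl{[(3E)-penta-1,3-dien-2-yl]oxy}silane; 3 mesityl oxide (4-methylpent-3-en-2-one)
Product: 4 1-[(1S,2S)-4-{[tert-butyl(dimethyl)silyl]oxy}-2,6,6-trimethylcyclohex-3-en-1-yl]ethan-1-one (acetyl and C5 methyl cis)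
Conditions: (S)-3,3-diphenyl-1-(2-methylphenyl)tetrahydro-1H,3H-pyrrolo[1,2-c][1,3,2]oxazaborole (20 mol%), HNTf2 (16 mol%), 2 (1.5 equiv, slow addition), CH2Cl2, −78 → −40 °C; Et3N quench
Reagents that add atoms: none
Why: Proposed new method: the N-protonated oxazaborolidine binds the ketone oxygen of 3 and lowers its LUMO, so that the nucleophilic CH2 terminus of the silyl enol ether (C2) attacks the β-carbon C1 and C5 then bonds to the α-carbon C6, either as a strongly asynchronous [4+2] cycloaddition or as a Mukaiyama–Michael addition followed by collapse of the boron enolate onto the silyloxocarbenium ion, which restores the C3=C4 silyl enol ether. The closest known reaction types are the racemic HNTf2-, AlCl3- or AlBr3/AlMe3-promoted cycloadditions of 2-silyloxydienes and of penta-1,3-diene with hindered β,β-disubstituted enones, mesityl oxide included, and the oxazaborolidinium-catalysed enantioselective Diels–Alder reactions of less substituted enones. The six-membered ring closes by the [4+2] mode, in the stepwise limit by a 6-(enolexo)-endo-trig Michael closure. C6 is controlled by the catalyst, whose aryl groups should leave only the Si face of the α-carbon of 3 open to C5; C5 follows from the endo approach of the acetyl group and is of no consequence, because it becomes trigonal in step 5 (a C5 epimer converges there). The step needs C2-to-C1 regiochemistry, secured by the polarity match between the enol ether terminus and the enone β-carbon, and enone face selection, which rests on the catalyst alone and therefore on suppressing free HNTf2 and silyl triflimide through the excess of oxazaborolidine over acid and the low temperature.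

**Step 3**
Reactants: 4 1-[(1S,2S)-4-{[tert-butyl(dimethyl)silyl]oxy}-2,6,6-trimethylcyclohex-3-en-1-yl]ethan-1-one
Product: 6 tert-butyl{[(3R,4S)-4-ethynyl-3,5,5-trimethylcyclohex-1-en-1-yl]oxy}dimethylsilane, via enol phosphate 5 (not isolated)
Conditions: LiN(i-Pr)2 (1.1 equiv), THF, −78 °C; ClP(O)(OEt)2, −78 → 0 °C; then LiN(i-Pr)2 (2.3 equiv), −78 °C → rt; aq. NH4Cl
Reagents that add atoms: none
Why: Kinetic deprotonation occurs at the acetyl methyl (the C6–H between C1 and C5 is too hindered), and O-phosphorylation followed by base-induced β-elimination of diethyl phosphate should give the terminal alkyne with C6 untouched (methyl ketone to alkyne conversion through the enol phosphate).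

**Step 4**
Reactants: 6 tert-butyl{[(3R,4S)-4-ethynyl-3,5,5-trimethylcyclohex-1-en-1-yl]oxy}dimethylsilane; 7 ethyl (2E)-3-iodobut-2-enoate
Product: 10 ethyl (2E,4E)-5-[(1S,2R)-4-{[tert-butyl(dimethyl)silyl]oxy}-2,6,6-trimethylcyclohex-3-en-1-yl]-3-methylpenta-2,4-dienoate, via alkenylzirconocene chloride 8 (not isolated), via alkenylzinc chloride 9 (not isolated)
Conditions: Cp2Zr(H)Cl (1.2 equiv), THF, rt, dark; then ZnCl2 (1.2 equiv), 7, Pd(PPh3)4 (5 mol%), THF, rt
Reagents that add atoms: none
Why: syn-Hydrozirconation places the metal on the terminal carbon and fixes 7E, and transmetalation to zinc followed by Negishi coupling proceeds with retention at both alkenes, so 9E comes from the iodoenoate; the trisubstituted silyl enol ether is inert to Cp2Zr(H)Cl.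

**Step 5**
Reactants: 10 ethyl (2E,4E)-5-[(1S,2R)-4-{[tert-butyl(dimethyl)silyl]oxy}-2,6,6-trimethylcyclohex-3-en-1-yl]-3-methylpenta-2,4-dienoate
Product: 11 ethyl (2E,4E)-3-methyl-5-[(1R)-2,6,6-trimethyl-4-oxocyclohex-2-en-1-yl]penta-2,4-dienoate
Conditions: Pd(OAc)2 (1.1 equiv), MeCN, rt → 40 °C; neutral work-up
Reagents that add atoms: none
Why: Saegusa–Ito oxidation: Pd(OAc)2 turns the silyl enol ether into a C4-bound palladium enolate and β-hydride elimination of the C5–H gives the C4=C5 enone; C1 is quaternary, so no other enone can form, and the neutral conditions should spare the doubly allylic C6–H.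

**Step 6**
Reactants: 11 ethyl (2E,4E)-3-methyl-5-[(1R)-2,6,6-trimethyl-4-oxocyclohex-2-en-1-yl]penta-2,4-dienoate
Product: 12 ethyl (2E,4E)-5-[(1R,4R)-4-hydroxy-2,6,6-trimethylcyclohex-2-en-1-yl]-3-methylpenta-2,4-dienoate (hydroxyl trans to the side chain)
Conditions: (S)-1-methyl-3,3-diphenyltetrahydro-1H,3H-pyrrolo[1,2-c][1,3,2]oxazaborole (20 mol%), catecholborane (1.5 equiv), toluene, −78 → −40 °C
Reagents that add atoms: none
Why: CBS reduction: with the alkenyl arm C4 as the larger ketone substituent, the (S)-oxazaborolidine–borane complex should deliver hydride to the face that gives the (3R)-carbinol, the ring's own bias (axial C1 methyl) is expected to favour the same trans alcohol, catecholborane at low temperature leaves the ester and dienes alone, and any (6S)-enone carried over from step 2 should end up mainly as a separable cis diastereomer.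

**Step 7**
Reactants: 12 ethyl (2E,4E)-5-[(1R,4R)-4-hydroxy-2,6,6-trimethylcyclohex-2-en-1-yl]-3-methylpenta-2,4-dienoate
Product: 13 ethyl (2E,4E)-5-[(1R,4R)-4-{[tert-butyl(dimethyl)silyl]oxy}-2,6,6-trimethylcyclohex-2-en-1-yl]-3-methylpenta-2,4-dienoate
Conditions: TBSCl, imidazole, DMF, rt
Reagents that add atoms: tert-butyldimethylsilyl chloride, CC(C)(C)[Si](C)(C)Cl
Why: Silylation of the secondary allylic alcohol protects C3–OH against the bromination of step 9 without touching the stereocentres (silyl ether formation).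

**Step 8**
Reactants: 13 ethyl (2E,4E)-5-[(1R,4R)-4-{[tert-butyl(dimethyl)silyl]oxy}-2,6,6-trimethylcyclohex-2-en-1-yl]-3-methylpenta-2,4-dienoate
Product: 14 (2E,4E)-5-[(1R,4R)-4-{[tert-butyl(dimethyl)silyl]oxy}-2,6,6-trimethylcyclohex-2-en-1-yl]-3-methylpenta-2,4-dien-1-ol
Conditions: i-Bu2AlH (2.2 equiv), CH2Cl2, −78 °C; aq. potassium sodium tartrate
Reagents that add atoms: none
Why: 1,2-Reduction of the conjugated ester by the aluminium hydride should give the primary dienyl alcohol with the alkene geometries and the silyl ether intact.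

**Step 9**
Reactants: 14 (2E,4E)-5-[(1R,4R)-4-{[tert-butyl(dimethyl)silyl]oxy}-2,6,6-trimethylcyclohex-2-en-1-yl]-3-methylpenta-2,4-dien-1-ol
Product: 16 {(2E,4E)-5-[(1R,4R)-4-{[tert-butyl(dimethyl)silyl]oxy}-2,6,6-trimethylcyclohex-2-en-1-yl]-3-methylpenta-2,4-dien-1-yl}triphenylphosphonium bromide, via dienyl bromide 15 (not isolated)
Conditions: CBr4 (1.1 equiv), PPh3 (1.1 equiv), CH2Cl2, 0 °C; then PPh3 (1.2 equiv), rt; precipitation with Et2O
Reagents that add atoms: triphenylphosphine, c1ccc(cc1)P(c1ccccc1)c1ccccc1; tetrabromomethane, BrC(Br)(Br)Br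
Why: Appel bromination of the primary allylic alcohol under neutral conditions, followed by SN2 quaternisation of the reactive dienyl bromide at its primary carbon, avoids the acid that would ionise the allylic C3 silyl ether.

**Step 10**
Reactants: 16 {(2E,4E)-5-[(1R,4R)-4-{[tert-butyl(dimethyl)silyl]oxy}-2,6,6-trimethylcyclohex-2-en-1-yl]-3-methylpenta-2,4-dien-1-yl}triphenylphosphonium bromide (2.2 equiv); 17 (2E,4E,6E)-2,7-dimethylocta-2,4,6-trienedial
Product: 19 (all-E)-(3R,3′R,6R,6′R)-3,3′-bis{[tert-butyl(dimethyl)silyl]oxy}-ε,ε-carotene, via C25 aldehyde 18 (not isolated)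
Conditions: NaOMe (2.4 equiv), CH2Cl2/MeOH, 0 °C → rt, dark; then n-heptane, reflux, Ar
Reagents that add atoms: none
Why: Twofold Wittig olefination of the dialdehyde with the semi-stabilised allylic ylide forms C11=C12 and C11′=C12′, and the sterically strained 11Z isomers should relax thermally to the all-E polyene.

**Step 11**
Reactants: 19 (all-E)-(3R,3′R,6R,6′R)-3,3′-bis{[tert-butyl(dimethyl)silyl]oxy}-ε,ε-carotene
Product: 20 (all-E)-(3R,3′R,6R,6′R)-ε,ε-carotene-3,3′-diol (the target)
Conditions: n-Bu4NF, THF, 0 °C → rt, dark, Ar; crystallisation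
Reagents that add atoms: none
Why: Fluoride-induced desilylation of the two secondary silyl ethers should free both hydroxyl groups without affecting the polyene or the four stereocentres.

**Compound list**
1 | (3E)-pent-3-en-2-one | C/C=C/C(C)=O | starting material
2 | tert-butyldimethyl{[(3E)-penta-1,3-dien-2-yl]oxy}silane | C/C=C/C(=C)O[Si](C)(C)C(C)(C)C | intermediate
3 | mesityl oxide (4-methylpent-3-en-2-one) | CC(C)=CC(C)=O | starting material
4 | 1-[(1S,2S)-4-{[tert-butyl(dimethyl)silyl]oxy}-2,6,6-trimethylcyclohex-3-en-1-yl]ethan-1-one | C[C@H]1C=C(O[Si](C)(C)C(C)(C)C)CC(C)(C)[C@H]1C(C)=O | intermediate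
5 | diethyl 1-[(1S,2S)-4-{[tert-butyl(dimethyl)silyl]oxy}-2,6,6-trimethylcyclohex-3-en-1-yl]ethenyl phosphate (not isolated) | C[C@H]1C=C(O[Si](C)(C)C(C)(C)C)CC(C)(C)[C@H]1C(=C)OP(=O)(OCC)OCC | intermediate
6 | tert-butyl{[(3R,4S)-4-ethynyl-3,5,5-trimethylcyclohex-1-en-1-yl]oxy}dimethylsilane | C[C@H]1C=C(O[Si](C)(C)C(C)(C)C)CC(C)(C)[C@H]1C#C | intermediate
7 | ethyl (2E)-3-iodobut-2-enoate | CCOC(=O)/C=C(\C)I | starting material
8 | (E)-alkenylzirconocene chloride Cp2Zr(Cl)–CH=CH–R, R = ring of 6 with both centres unchanged (not isolated; cyclopentadienyl rings written σ-bound) | C[C@H]1C=C(O[Si](C)(C)C(C)(C)C)CC(C)(C)[C@H]1/C=C/[Zr](Cl)(C1C=CC=C1)C1C=CC=C1 | intermediate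
9 | (E)-alkenylzinc chloride ClZn–CH=CH–R, same R (not isolated) | C[C@H]1C=C(O[Si](C)(C)C(C)(C)C)CC(C)(C)[C@H]1/C=C/[Zn]Cl | intermediate
10 | ethyl (2E,4E)-5-[(1S,2R)-4-{[tert-butyl(dimethyl)silyl]oxy}-2,6,6-trimethylcyclohex-3-en-1-yl]-3-methylpenta-2,4-dienoate | C[C@H]1C=C(O[Si](C)(C)C(C)(C)C)CC(C)(C)[C@H]1/C=C/C(C)=C/C(=O)OCC | intermediate
11 | ethyl (2E,4E)-3-methyl-5-[(1R)-2,6,6-trimethyl-4-oxocyclohex-2-en-1-yl]penta-2,4-dienoate | CC1=CC(=O)CC(C)(C)[C@H]1/C=C/C(C)=C/C(=O)OCC | intermediate
12 | ethyl (2E,4E)-5-[(1R,4R)-4-hydroxy-2,6,6-trimethylcyclohex-2-en-1-yl]-3-methylpenta-2,4-dienoate | CC1=C[C@H](O)CC(C)(C)[C@H]1/C=C/C(C)=C/C(=O)OCC | intermediate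
13 | ethyl (2E,4E)-5-[(1R,4R)-4-{[tert-butyl(dimethyl)silyl]oxy}-2,6,6-trimethylcyclohex-2-en-1-yl]-3-methylpenta-2,4-dienoate | CC1=C[C@H](O[Si](C)(C)C(C)(C)C)CC(C)(C)[C@H]1/C=C/C(C)=C/C(=O)OCC | intermediate
14 | (2E,4E)-5-[(1R,4R)-4-{[tert-butyl(dimethyl)silyl]oxy}-2,6,6-trimethylcyclohex-2-en-1-yl]-3-methylpenta-2,4-dien-1-ol | CC1=C[C@H](O[Si](C)(C)C(C)(C)C)CC(C)(C)[C@H]1/C=C/C(C)=C/CO | intermediate
15 | {[(1R,4R)-4-[(1E,3E)-5-bromo-3-methylpenta-1,3-dien-1-yl]-3,5,5-trimethylcyclohex-2-en-1-yl]oxy}(tert-butyl)dimethylsilane (not isolated) | CC1=C[C@H](O[Si](C)(C)C(C)(C)C)CC(C)(C)[C@H]1/C=C/C(C)=C/CBr | intermediate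
16 | {(2E,4E)-5-[(1R,4R)-4-{[tert-butyl(dimethyl)silyl]oxy}-2,6,6-trimethylcyclohex-2-en-1-yl]-3-methylpenta-2,4-dien-1-yl}triphenylphosphonium bromide | CC1=C[C@H](O[Si](C)(C)C(C)(C)C)CC(C)(C)[C@H]1/C=C/C(C)=C/C[P+](c1ccccc1)(c1ccccc1)c1ccccc1.[Br-] | intermediate
17 | (2E,4E,6E)-2,7-dimethylocta-2,4,6-trienedial | O=C/C(C)=C/C=C/C=C(C)/C=O | starting material
18 | (2E,4E,6E,8E,10E,12E)-13-[(1R,4R)-4-{[tert-butyl(dimethyl)silyl]oxy}-2,6,6-trimethylcyclohex-2-en-1-yl]-2,7,11-trimethyltrideca-2,4,6,8,10,12-hexaenal (not isolated; expected as an 8E/8Z mixture, 8E shown) | CC1=C[C@H](O[Si](C)(C)C(C)(C)C)CC(C)(C)[C@H]1/C=C/C(C)=C/C=C/C(C)=C/C=C/C=C(C)/C=O | intermediate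
19 | (all-E)-(3R,3′R,6R,6′R)-3,3′-bis{[tert-butyl(dimethyl)silyl]oxy}-ε,ε-carotene | CC1=C[C@H](O[Si](C)(C)C(C)(C)C)CC(C)(C)[C@H]1/C=C/C(C)=C/C=C/C(C)=C/C=C/C=C(C)/C=C/C=C(C)/C=C/[C@H]1C(C)=C[C@H](O[Si](C)(C)C(C)(C)C)CC1(C)C | intermediate
20 | (all-E)-(3R,3′R,6R,6′R)-ε,ε-carotene-3,3′-diol | CC1=C[C@H](O)CC(C)(C)[C@H]1/C=C/C(C)=C/C=C/C(C)=C/C=C/C=C(C)/C=C/C=C(C)/C=C/[C@H]1C(C)=C[C@H](O)CC1(C)C | target

**Step count**
Total: 11 steps. Longest linear sequence: 11 steps (1 → 20); 3, 7 and 17 are used as bought.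

**Steps most likely to fail**

1. Step 2. The hindered β,β-dimethyl enone may react too slowly at low temperature, the diene may be protodesilylated by the acid, and a silyl-triflimide-catalysed racemic pathway may erode the enantioselectivity. Fallback: setting out from 2 and 3, the cycloaddition is run without chiral information under catalytic HNTf2 or AlBr3/AlMe3 in CH2Cl2, a known way of joining 2-silyloxydienes to hindered β,β-disubstituted enones. This should give the racemic cis ketone F1. Its enantiomers are then separated by preparative chromatography on a cellulose tris(3,5-dimethylphenylcarbamate) stationary phase; the (1S,2S) enantiomer is 4, where the route is rejoined.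

2. Step 5. Transmetalation of the bulky silyl enol ether to palladium may be slow, the enol ether may hydrolyse to the saturated ketone, and palladium hydride may migrate the double bonds or epimerise the doubly allylic C6. Fallback: setting out from 10, PhSeCl in CH2Cl2 at −78 °C should give the α-phenylselanyl ketone F2 (selenium on C4, trans to the C5 methyl). H2O2 with pyridine at 0 °C oxidises it to the selenoxide F3, which loses benzeneselenenic acid by syn-elimination with the cis C5–H in the same flask and returns to the route at 11.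

3. Step 6. Facial selectivity at C3 may be poor if catalyst control and the ring's own bias do not cooperate, and the β-methyl enone may be reduced sluggishly. Fallback: setting out from 11, NaBH4/CeCl3·7H2O in EtOH at −40 °C gives 12 together with its C3 epimer, the cis alcohol F4. After chromatographic separation, F4 is inverted by a Mitsunobu reaction (4-nitrobenzoic acid, PPh3, diisopropyl azodicarboxylate) to the (3R)-4-nitrobenzoate F5, and ethanolysis (K2CO3, EtOH) returns to the route at 12.

**Further compounds**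
F1 | step 2 | racemic cis-1-[4-{[tert-butyl(dimethyl)silyl]oxy}-2,6,6-trimethylcyclohex-3-en-1-yl]ethan-1-one (both enantiomers written) | C[C@H]1C=C(O[Si](C)(C)C(C)(C)C)CC(C)(C)[C@H]1C(C)=O.C[C@@H]1C=C(O[Si](C)(C)C(C)(C)C)CC(C)(C)[C@@H]1C(C)=O
F2 | step 5 | ethyl (2E,4E)-3-methyl-5-[2,6,6-trimethyl-4-oxo-3-(phenylselanyl)cyclohexyl]penta-2,4-dienoate, ring centres C5 and C6 as in 10, selenium trans to the C5 methyl | C[C@H]1[C@H]([Se]c2ccccc2)C(=O)CC(C)(C)[C@H]1/C=C/C(C)=C/C(=O)OCC
F3 | step 5 | selenoxide of F2 (not isolated) | C[C@H]1[C@H]([Se](=O)c2ccccc2)C(=O)CC(C)(C)[C@H]1/C=C/C(C)=C/C(=O)OCC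
F4 | step 6 | ethyl (2E,4E)-5-[(1R,4S)-4-hydroxy-2,6,6-trimethylcyclohex-2-en-1-yl]-3-methylpenta-2,4-dienoate | CC1=C[C@@H](O)CC(C)(C)[C@H]1/C=C/C(C)=C/C(=O)OCC
F5 | step 6 | ethyl (2E,4E)-3-methyl-5-[(1R,4R)-2,6,6-trimethyl-4-[(4-nitrobenzoyl)oxy]cyclohex-2-en-1-yl]penta-2,4-dienoate | CC1=C[C@H](OC(=O)c2ccc(cc2)[N+](=O)[O-])CC(C)(C)[C@H]1/C=C/C(C)=C/C(=O)OCC
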